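## Retrosynthetic overview

1. Cα–Cβ, the C(=O)–CH(O) bond (key step): aryl aldehyde 1 and (benzyloxy)acetaldehyde 2, two carbonyl carbons that are both normally electrophilic, are joined by a chiral triazolylidene through the acyl anion equivalent 3 (Breslow intermediate) to give (S)-acyloin 4. This step creates the only stereocentre.
2. Cβ–OAr: vanillic acid 5 (through its potassium salt 6) gives benzyl vanillate 7. Mitsunobu coupling of 4 with 7 (through alkoxyphosphonium salt 8) gives aryl ether 9 with inversion, (S) → (R).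
3. One hydrogenolysis removes the three benzyl groups of 9 and gives target 10.
4. No ring is formed; both benzene rings are bought (in 1 and 5).

The enantiomer of the precatalyst that gives the (S)-acyloin is used in step 1.

Precatalyst for step 1: 5-[hydroxy(diphenyl)methyl]-2-(pentafluorophenyl)-6,7-dihydro-5H-pyrrolo[2,1-c][1,2,4]triazol-2-ium tetrafluoroborate, SMILES OC(c1ccccc1)(c1ccccc1)C1CCc2nn(-c3c(F)c(F)c(F)c(F)c3F)c[n+]12.F[B-](F)(F)F

## Route

Step 1
Reactants: 1 4-(benzyloxy)-3,5-dimethoxybenzaldehyde; 2 (benzyloxy)acetaldehyde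
Product: 4 (2S)-3-(benzyloxy)-1-[4-(benzyloxy)-3,5-dimethoxyphenyl]-2-hydroxypropan-1-one, via NHC-bound Breslow intermediate 3 (not isolated)
Conditions: enantiopure triazolium BF4 precatalyst (10 mol %, antipode that gives 4), Rb2CO3 (10 mol %), THF, 4 Å MS, 0 °C, N2; 2 (1.0 equiv) added over 8 h to 1 (1.5 equiv); AcOH quench; recrystallise to raise ee
Reagents that add atoms: none
Why: Proposed new method: the triazolylidene adds to 1 and the adduct is deprotonated to Breslow intermediate 3, an acyl anion equivalent, which attacks the far more electrophilic α-alkoxy aldehyde 2 (kept at low concentration so that it acts only as acceptor) on the face left open by the CPh2OH arm of the catalyst, setting C2 as (S); the closest known reactions are the enantioselective triazolium-catalysed benzoin condensation and the chemoselective NHC-catalysed crossed acyloin and hydroxymethylation reactions of aromatic aldehydes with reactive aliphatic aldehydes.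

Step 2
Reactants: 5 vanillic acid (4-hydroxy-3-methoxybenzoic acid)
Product: 7 benzyl 4-hydroxy-3-methoxybenzoate, via potassium vanillate 6 (not isolated)
Conditions: KHCO3 (1.1 equiv), BnBr (1.05 equiv), DMF, rt → 40 °C
Reagents that add atoms: benzyl bromide, BrCc1ccccc1
Why: Bicarbonate deprotonates only the carboxylic acid, not the phenol, so SN2 O-alkylation of the carboxylate gives the benzyl ester and leaves the phenol free for step 3.

Step 3
Reactants: 4 (2S)-3-(benzyloxy)-1-[4-(benzyloxy)-3,5-dimethoxyphenyl]-2-hydroxypropan-1-one; 7 benzyl 4-hydroxy-3-methoxybenzoate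
Product: 9 benzyl 4-{[(2R)-3-(benzyloxy)-1-[4-(benzyloxy)-3,5-dimethoxyphenyl]-1-oxopropan-2-yl]oxy}-3-methoxybenzoate, via alkoxytriphenylphosphonium aryloxide 8 (not isolated)
Conditions: PPh3 (1.5 equiv), DIAD (1.5 equiv), 7 (1.3 equiv), toluene, −20 °C → rt; neutral work-up
Reagents that add atoms: none
Why: Mitsunobu reaction: the acidic phenol 7 (pKa about 8.5) protonates the betaine and its aryloxide displaces Ph3P=O from alkoxyphosphonium 8 by SN2 at the carbonyl-activated carbon with clean inversion, (S) → (R), and no base stronger than the aryloxide is present to epimerise the new α-aryloxy ketone.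

Step 4
Reactants: 9 benzyl 4-{[(2R)-3-(benzyloxy)-1-[4-(benzyloxy)-3,5-dimethoxyphenyl]-1-oxopropan-2-yl]oxy}-3-methoxybenzoate
Product: 10 4-{[(2R)-3-hydroxy-1-(4-hydroxy-3,5-dimethoxyphenyl)-1-oxopropan-2-yl]oxy}-3-methoxybenzoic acid
Conditions: H2 (1 atm), 20% Pd(OH)2/C, EtOAc–THF 1:1, rt, stopped after uptake of 3 equiv H2; filter through Celite, no basic work-up
Reagents that add atoms: none
Why: Catalytic hydrogenolysis cleaves the aryl benzyl ether, the benzyl ester and the alkyl benzyl ether under neutral conditions that do not enolise the α-aryloxy ketone or touch the methyl ethers, so the (R) centre set in step 3 is carried unchanged into the target.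

## Compound list

1 | 4-(benzyloxy)-3,5-dimethoxybenzaldehyde | COc1cc(C=O)cc(OC)c1OCc1ccccc1 | starting material
2 | (benzyloxy)acetaldehyde | O=CCOCc1ccccc1 | starting material
3 | Breslow intermediate: [4-(benzyloxy)-3,5-dimethoxyphenyl]{5-[hydroxy(diphenyl)methyl]-2-(pentafluorophenyl)-6,7-dihydro-2H-pyrrolo[2,1-c][1,2,4]triazol-3(5H)-ylidene}methanol (hand of the catalyst not drawn, here or in the precatalyst) | OC(=C1N(c2c(F)c(F)c(F)c(F)c2F)N=C2CCC(C(O)(c3ccccc3)c3ccccc3)N12)c1cc(OC)c(OCc2ccccc2)c(OC)c1 | intermediate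
4 | (2S)-3-(benzyloxy)-1-[4-(benzyloxy)-3,5-dimethoxyphenyl]-2-hydroxypropan-1-one | O[C@@H](COCc1ccccc1)C(=O)c1cc(OC)c(OCc2ccccc2)c(OC)c1 | intermediate
5 | vanillic acid (4-hydroxy-3-methoxybenzoic acid) | COc1cc(C(=O)O)ccc1O | starting material
6 | potassium 4-hydroxy-3-methoxybenzoate (potassium vanillate) | COc1cc(C(=O)[O-])ccc1O.[K+] | intermediate
7 | benzyl 4-hydroxy-3-methoxybenzoate (benzyl vanillate) | COc1cc(C(=O)OCc2ccccc2)ccc1O | intermediate
8 | {[(2S)-3-(benzyloxy)-1-[4-(benzyloxy)-3,5-dimethoxyphenyl]-1-oxopropan-2-yl]oxy}triphenylphosphonium 4-[(benzyloxy)carbonyl]-2-methoxyphenoxide | c1ccccc1[P+](c1ccccc1)(c1ccccc1)O[C@@H](COCc1ccccc1)C(=O)c1cc(OC)c(OCc2ccccc2)c(OC)c1.COc1cc(C(=O)OCc2ccccc2)ccc1[O-] | intermediate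
9 | benzyl 4-{[(2R)-3-(benzyloxy)-1-[4-(benzyloxy)-3,5-dimethoxyphenyl]-1-oxopropan-2-yl]oxy}-3-methoxybenzoate | COc1cc(C(=O)OCc2ccccc2)ccc1O[C@H](COCc1ccccc1)C(=O)c1cc(OC)c(OCc2ccccc2)c(OC)c1 | intermediate
10 | 4-{[(2R)-3-hydroxy-1-(4-hydroxy-3,5-dimethoxyphenyl)-1-oxopropan-2-yl]oxy}-3-methoxybenzoic acid (CNP0507417.1) | COc1cc(C(=O)O)ccc1O[C@H](CO)C(=O)c1cc(OC)c(O)c(OC)c1 | target

## Step count and risks

Total step count: 4. Longest linear sequence: 3 steps (1 → 4 → 9 → 10); step 2 is a one-step side branch.

The three steps most likely to fail: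

1. Step 1 (highest risk). Aldehyde 2 may self-condense or act as the acyl donor, and the enantioselectivity of this crossed reaction is untested. The fallback sets out from 1 and 2 and comes back at 4. It keeps the same acyl anion bond construction but uses an enzyme and then corrects the configuration. Aldehydes 1 and 2 are coupled with the thiamine-diphosphate-dependent benzaldehyde lyase from Pseudomonas fluorescens (ThDP, MgSO4, phosphate buffer pH 8 with 25% DMSO, 30 °C). This enzyme gives only the aryl ketone regioisomer, but as the (R)-enantiomer, (2R)-3-(benzyloxy)-1-[4-(benzyloxy)-3,5-dimethoxyphenyl]-2-hydroxypropan-1-one F1. Mitsunobu inversion with chloroacetic acid (PPh3, DIAD, THF, 0 °C) then gives (2S)-3-(benzyloxy)-1-[4-(benzyloxy)-3,5-dimethoxyphenyl]-1-oxopropan-2-yl chloroacetate F2. Methanolysis of this activated ester (MeOH, catalytic K2CO3, −20 °C) releases (S)-acyloin 4, and the route continues with step 3.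

2. Step 3. The alkoxyphosphonium salt of an α-ketol can eliminate to the β-benzyloxy enone or lose configuration by enolisation. The fallback sets out from 4 and comes back at 9. It separates activation from displacement. Acyloin 4 is converted with Tf2O and 2,6-lutidine (CH2Cl2, −78 °C) into (2S)-3-(benzyloxy)-1-[4-(benzyloxy)-3,5-dimethoxyphenyl]-1-oxopropan-2-yl trifluoromethanesulfonate F3. This is used cold and at once with phenol 7 and K2CO3 in MeCN (−20 → 0 °C), where SN2 displacement with inversion gives 9.

3. Step 4. The primary alkyl benzyl ether is the slowest of the three to cleave, and the aryl ketone may be reduced while it is still present. The fallback sets out from 9 and comes back at 10. It replaces hydrogenolysis with a non-reductive Lewis-acid debenzylation: BCl3 (6 equiv) and pentamethylbenzene (10 equiv) as cation scavenger, CH2Cl2, −78 → −40 °C, MeOH quench. All three benzyl groups are removed directly to give 10 with no reducing agent present; no new compound is made on the way (F0).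

Further compounds
F1 | step 1 | (2R)-3-(benzyloxy)-1-[4-(benzyloxy)-3,5-dimethoxyphenyl]-2-hydroxypropan-1-one | O[C@H](COCc1ccccc1)C(=O)c1cc(OC)c(OCc2ccccc2)c(OC)c1
F2 | step 1 | (2S)-3-(benzyloxy)-1-[4-(benzyloxy)-3,5-dimethoxyphenyl]-1-oxopropan-2-yl chloroacetate | O=C(CCl)O[C@@H](COCc1ccccc1)C(=O)c1cc(OC)c(OCc2ccccc2)c(OC)c1
F3 | step 3 | (2S)-3-(benzyloxy)-1-[4-(benzyloxy)-3,5-dimethoxyphenyl]-1-oxopropan-2-yl trifluoromethanesulfonate | FC(F)(F)S(=O)(=O)O[C@@H](COCc1ccccc1)C(=O)c1cc(OC)c(OCc2ccccc2)c(OC)c1
F0 | step 4 | none | none
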